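**Plan**

- Retrosynthesis: cut (i) the ring A–C(=O) bond of the chalcone (aryllithium + cinnamic Weinreb amide), (ii) the C3–C4 bond of the oxane, which opens the ring, (iii) the enol ether C=CH2 back to an aryl ester C=O, (iv) the ring A–C4 bond (aryllithium + aldehyde), (v) the ester C–O bond and the allyl–C6 bond.
- Forward: the C6 carbinol is made by asymmetric allylation, acylated with the C2 aryl acid, cut to the C4 aldehyde, joined to lithiated ring A, and methylenated; then the oxane, the only ring formed in the route, is closed. Ring A is afterwards brominated, lithiated and acylated to the chalcone, and the five MOM ethers are removed last.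
- Enabling feature: oxane C4 carries ring A, whose two ortho oxygens and para oxygen stabilise a cation on C4. C2 carries both the ring oxygen O1 and a 4-oxyphenyl ring, so C2=C3 can be an electron-rich 1-aryl enol ether, and the cyclised ion is an aryl-stabilised oxocarbenium ion at C2 that a silane reduces.
- Helpers: a benzylic OSiMe3 leaving group on C4 (lost in the ring closure), a bromine on ring A (lost on lithiation), MOM ethers (lost at the end).
- Stereochemistry: C6 comes from reagent-controlled Brown allylation. C4 and C2 both come from C6 in the ring closure (chair transition state, then axial hydride delivery). The C4 configuration of the open-chain precursor is erased on ionisation. The (E)-alkene comes from the Horner–Wadsworth–Emmons reaction.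

Key step: step 10

Remark: MOM = methoxymethyl; the oxane is numbered O1, C2 (4-oxyphenyl), C3, C4 (ring A), C5, C6 (arylethyl); ring A is the trioxygenated ring.

**Route**

Step 1
Reactants: 1 methyl 3-(4-hydroxyphenyl)propanoate
Product: 2 methyl 3-[4-(methoxymethoxy)phenyl]propanoate
Conditions: MOMCl, i-Pr2NEt, CH2Cl2, 0 °C → rt
Reagents that add atoms: chloromethyl methyl ether (MOMCl), COCCl
Why: O-alkylation of the phenol (MOM protection) should be clean because the phenol is the only acidic site.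

Step 2
Reactants: 2 methyl 3-[4-(methoxymethoxy)phenyl]propanoate
Product: 4 3-[4-(methoxymethoxy)phenyl]propanal, via aluminium hemiacetal 3 (not isolated)
Conditions: i-Bu2AlH (1.05 equiv), CH2Cl2, −78 °C; aq. Rochelle salt
Reagents that add atoms: none
Why: At −78 °C the tetrahedral aluminium hemiacetal persists and collapses to the aldehyde only on work-up (partial ester reduction with i-Bu2AlH).

Step 3
Reactants: 4 3-[4-(methoxymethoxy)phenyl]propanal
Product: 6 (3S)-1-[4-(methoxymethoxy)phenyl]hex-5-en-3-ol, via borinate ester 5 (not isolated)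
Conditions: allylB(Ipc)2 [from (+)-Ipc2BOMe, allylMgBr, Et2O], −78 °C; then NaOH, H2O2, 0 °C → rt
Reagents that add atoms: B-allylbis(isopinocampheyl)borane of the (−)-α-pinene series, C=CCB([C@H]1C[C@H]2C[C@@H]([C@@H]1C)C2(C)C)[C@H]1C[C@H]2C[C@@H]([C@@H]1C)C2(C)C
Why: Brown allylation through a closed chair transition state, in which the isopinocampheyl groups of the (−)-α-pinene series direct the allyl group to the Re face of the aldehyde, should set the (S) carbinol that becomes C6 of the oxane.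

Step 4
Reactants: 7 4-(methoxymethoxy)benzaldehyde
Product: 8 4-(methoxymethoxy)benzoic acid
Conditions: NaClO2, NaH2PO4, 2-methyl-2-butene, t-BuOH/H2O, rt
Reagents that add atoms: sodium chlorite, [Na+].[O-]Cl=O
Why: Pinnick oxidation at buffered pH leaves the aryl MOM ether intact while the alkene scavenger removes hypochlorous acid.

Step 5
Reactants: 6 (3S)-1-[4-(methoxymethoxy)phenyl]hex-5-en-3-ol; 8 4-(methoxymethoxy)benzoic acid
Product: 9 (3S)-1-[4-(methoxymethoxy)phenyl]hex-5-en-3-yl 4-(methoxymethoxy)benzoate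
Conditions: DCC, DMAP (cat.), CH2Cl2, 0 °C → rt
Reagents that add atoms: none
Why: Steglich esterification acylates the secondary alcohol at oxygen with retention at the carbinol carbon and brings in the carbon that becomes C2 together with its aryl group.

Step 6
Reactants: 9 (3S)-1-[4-(methoxymethoxy)phenyl]hex-5-en-3-yl 4-(methoxymethoxy)benzoate
Product: 11 (3S)-5-[4-(methoxymethoxy)phenyl]-1-oxopentan-3-yl 4-(methoxymethoxy)benzoate, via ozonide 10 (not isolated)
Conditions: O3, CH2Cl2, −78 °C (stopped at the first blue colour); then PPh3, −78 °C → rt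
Reagents that add atoms: ozone, [O-][O+]=O
Why: Ozonolysis with reductive work-up cleaves the terminal alkene much faster than ozone attacks the alkoxyarenes and gives the aldehyde carbon that becomes C4.

Step 7
Reactants: 12 5-methoxyresorcinol
Product: 13 1-methoxy-3,5-bis(methoxymethoxy)benzene
Conditions: MOMCl (2.5 equiv), i-Pr2NEt, CH2Cl2, 0 °C → rt
Reagents that add atoms: chloromethyl methyl ether (MOMCl), COCCl
Why: Double MOM protection installs the two acetal groups that later direct lithiation and can be removed without touching the methyl ether.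

Step 8
Reactants: 13 1-methoxy-3,5-bis(methoxymethoxy)benzene; 11 (3S)-5-[4-(methoxymethoxy)phenyl]-1-oxopentan-3-yl 4-(methoxymethoxy)benzoate
Product: 16 (1RS,3S)-1-[4-methoxy-2,6-bis(methoxymethoxy)phenyl]-5-[4-(methoxymethoxy)phenyl]-1-[(trimethylsilyl)oxy]pentan-3-yl 4-(methoxymethoxy)benzoate, via aryllithium 14 (not isolated), via lithium alkoxide 15 (not isolated)
Conditions: 13, n-BuLi, THF, 0 °C; then 11, −78 °C; then TMSCl, −78 → −20 °C
Reagents that add atoms: chlorotrimethylsilane, C[Si](C)(C)Cl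
Why: Directed ortho-lithiation between the two MOM ethers gives 14, whose 1,2-addition to the aldehyde at −78 °C is far faster than attack on the electron-rich benzoate, and silylation of alkoxide 15 in the cold forestalls 1,3-acyl migration; the carbinol centre forms without control, which is harmless because it is ionised in step 10.

Step 9
Reactants: 16 (1RS,3S)-1-[4-methoxy-2,6-bis(methoxymethoxy)phenyl]-5-[4-(methoxymethoxy)phenyl]-1-[(trimethylsilyl)oxy]pentan-3-yl 4-(methoxymethoxy)benzoate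
Product: 17 {[(1RS,3S)-1-[4-methoxy-2,6-bis(methoxymethoxy)phenyl]-5-[4-(methoxymethoxy)phenyl]-3-({1-[4-(methoxymethoxy)phenyl]ethenyl}oxy)pentyl]oxy}trimethylsilane
Conditions: Cp2TiMe2 (3 equiv), toluene/THF, 65 °C, dark
Reagents that add atoms: dimethyltitanocene (Petasis reagent), [CH3-].[CH3-].c1cc[cH-]c1.c1cc[cH-]c1.[Ti+4]
Why: Petasis methylenation converts the aryl ester carbonyl into the 1-aryl enol ether through a titanocene methylidene and an oxatitanacyclobutane, under non-acidic conditions that the silyl ether and the MOM ethers tolerate.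

Step 10
Reactants: 17 {[(1RS,3S)-1-[4-methoxy-2,6-bis(methoxymethoxy)phenyl]-5-[4-(methoxymethoxy)phenyl]-3-({1-[4-(methoxymethoxy)phenyl]ethenyl}oxy)pentyl]oxy}trimethylsilane
Product: 20 (2S,4R,6S)-4-[4-methoxy-2,6-bis(methoxymethoxy)phenyl]-2-[4-(methoxymethoxy)phenyl]-6-{2-[4-(methoxymethoxy)phenyl]ethyl}oxane, via benzylic cation 18 (not isolated), via oxocarbenium ion 19 (not isolated)
Conditions: TMSOTf (0.3 equiv), Et3SiH (3 equiv), 2,6-di-tert-butyl-4-methylpyridine (0.5 equiv), CH2Cl2, −78 → −40 °C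
Reagents that add atoms: none
Why: Proposed new method: catalytic TMSOTf ionises the benzylic silyl ether of either epimer of 17 to the 2,4,6-trialkoxybenzyl cation 18, the CH2 terminus of the 1-aryl enol ether attacks it, and the resulting 2-aryl oxocarbenium ion 19 takes hydride from Et3SiH, which returns the silyl triflate; no proton is formed in this cycle. The closest known reaction types are the Prins and Petasis–Ferrier oxane syntheses (alkene or enol ether plus oxocarbenium ion, but forming the C2–C3 bond), SN1 alkylation of enol ethers by stabilised benzylic cations, and silane reduction of cyclic 2-aryl oxocarbenium ions to 2,6-cis oxanes. The oxane closes in a 6-(enolendo)-exo-trig mode through a chair transition state. C4 is controlled by C6: with the C6 arylethyl chain equatorial, ring A takes the pseudo-equatorial site on the planar cationic carbon, which gives the 4,6-cis (4R) arrangement, and the old C4 configuration is erased so both epimers converge. C2 is set by axial hydride delivery to the half-chair ion 19, which puts the 4-(methoxymethoxy)phenyl group equatorial (2S), cis to the other two substituents. The step needs ring closure to outrun hydride capture or proton loss of 18 and needs the enol ether to stay unprotonated: the six-membered intramolecular attack of a nucleophile far stronger than the anisole-type rings on a long-lived, strongly stabilised cation, the proton-free cycle, the hindered pyridine buffer and −78 °C should secure this.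

Step 11
Reactants: 20 (2S,4R,6S)-4-[4-methoxy-2,6-bis(methoxymethoxy)phenyl]-2-[4-(methoxymethoxy)phenyl]-6-{2-[4-(methoxymethoxy)phenyl]ethyl}oxane
Product: 21 (2S,4R,6S)-4-[3-bromo-4-methoxy-2,6-bis(methoxymethoxy)phenyl]-2-[4-(methoxymethoxy)phenyl]-6-{2-[4-(methoxymethoxy)phenyl]ethyl}oxane
Conditions: NBS (1.0 equiv), MeCN, −20 → 0 °C, dark
Reagents that add atoms: N-bromosuccinimide, O=C1CCC(=O)N1Br
Why: Electrophilic aromatic bromination should occur on ring A, by far the most electron-rich arene, at one of its two equivalent free positions (each between OMe and OMOM), and the first bromine slows a second substitution.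

Step 12
Reactants: 7 4-(methoxymethoxy)benzaldehyde; 22 diethyl {2-[methoxy(methyl)amino]-2-oxoethyl}phosphonate
Product: 24 (2E)-N-methoxy-3-[4-(methoxymethoxy)phenyl]-N-methylprop-2-enamide, via sodium phosphonate carbanion 23 (not isolated)
Conditions: 22, NaH, THF, 0 °C; then 7, 0 °C → rt
Reagents that add atoms: none
Why: Horner–Wadsworth–Emmons olefination with the stabilised Weinreb phosphonate gives the (E)-enamide because the oxaphosphetane forms reversibly and the trans isomer eliminates.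

Step 13
Reactants: 21 (2S,4R,6S)-4-[3-bromo-4-methoxy-2,6-bis(methoxymethoxy)phenyl]-2-[4-(methoxymethoxy)phenyl]-6-{2-[4-(methoxymethoxy)phenyl]ethyl}oxane; 24 (2E)-N-methoxy-3-[4-(methoxymethoxy)phenyl]-N-methylprop-2-enamide
Product: 27 (2E)-1-{6-methoxy-2,4-bis(methoxymethoxy)-3-[(2S,4R,6S)-2-[4-(methoxymethoxy)phenyl]-6-{2-[4-(methoxymethoxy)phenyl]ethyl}oxan-4-yl]phenyl}-3-[4-(methoxymethoxy)phenyl]prop-2-en-1-one, via aryllithium 25 (not isolated), via tetrahedral lithium adduct 26 (not isolated)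
Conditions: 21, n-BuLi, THF, −78 °C; then 24, −78 → −20 °C; then AcOH
Reagents that add atoms: none
Why: Bromine–lithium exchange gives 25 at the defined ring position, and its carbonyl addition to the Weinreb amide stops at chelate 26, which releases the enone only on work-up (Weinreb ketone synthesis), so neither over-addition nor loss of the (E)-alkene is expected.

Step 14
Reactants: 27 (2E)-1-{6-methoxy-2,4-bis(methoxymethoxy)-3-[(2S,4R,6S)-2-[4-(methoxymethoxy)phenyl]-6-{2-[4-(methoxymethoxy)phenyl]ethyl}oxan-4-yl]phenyl}-3-[4-(methoxymethoxy)phenyl]prop-2-en-1-one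
Product: 28 (2E)-1-{2,4-dihydroxy-3-[(2S,4R,6S)-2-(4-hydroxyphenyl)-6-[2-(4-hydroxyphenyl)ethyl]oxan-4-yl]-6-methoxyphenyl}-3-(4-hydroxyphenyl)prop-2-en-1-one (CNP0215517.1)
Conditions: 3 M aq. HCl, MeOH, rt → 40 °C
Reagents that add atoms: none
Why: Acid-catalysed acetal exchange with methanol (MOM removal, a deprotection with close precedent on 2'-hydroxy-6'-methoxychalcones) frees the five phenols, the aryl methyl ether is inert, and the all-equatorial oxane is the thermodynamically preferred isomer, so reversible benzylic C–O ionisation should not change it.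

**Compound list**

1 | methyl 3-(4-hydroxyphenyl)propanoate | COC(=O)CCc1ccc(O)cc1 | starting material
2 | methyl 3-[4-(methoxymethoxy)phenyl]propanoate | COCOc1ccc(CCC(=O)OC)cc1 | intermediate
3 | diisobutyl{1-methoxy-3-[4-(methoxymethoxy)phenyl]propoxy}aluminium | COCOc1ccc(CCC(OC)O[Al](CC(C)C)CC(C)C)cc1 | intermediate
4 | 3-[4-(methoxymethoxy)phenyl]propanal | COCOc1ccc(CCC=O)cc1 | intermediate
5 | (3S)-1-[4-(methoxymethoxy)phenyl]hex-5-en-3-yl bis(isopinocampheyl)borinate | C=CC[C@H](CCc1ccc(OCOC)cc1)OB([C@H]1C[C@H]2C[C@@H]([C@@H]1C)C2(C)C)[C@H]1C[C@H]2C[C@@H]([C@@H]1C)C2(C)C | intermediate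
6 | (3S)-1-[4-(methoxymethoxy)phenyl]hex-5-en-3-ol | C=CC[C@H](CCc1ccc(OCOC)cc1)O | intermediate
7 | 4-(methoxymethoxy)benzaldehyde | COCOc1ccc(C=O)cc1 | starting material
8 | 4-(methoxymethoxy)benzoic acid | COCOc1ccc(C(=O)O)cc1 | intermediate
9 | (3S)-1-[4-(methoxymethoxy)phenyl]hex-5-en-3-yl 4-(methoxymethoxy)benzoate | C=CC[C@H](CCc1ccc(OCOC)cc1)OC(=O)c1ccc(OCOC)cc1 | intermediate
10 | (2S)-4-[4-(methoxymethoxy)phenyl]-1-(1,2,4-trioxolan-3-yl)butan-2-yl 4-(methoxymethoxy)benzoate (ozonide) | C1OOC(C[C@H](CCc2ccc(OCOC)cc2)OC(=O)c2ccc(OCOC)cc2)O1 | intermediate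
11 | (3S)-5-[4-(methoxymethoxy)phenyl]-1-oxopentan-3-yl 4-(methoxymethoxy)benzoate | O=CC[C@H](CCc1ccc(OCOC)cc1)OC(=O)c1ccc(OCOC)cc1 | intermediate
12 | 5-methoxyresorcinol (5-methoxybenzene-1,3-diol) | COc1cc(O)cc(O)c1 | starting material
13 | 1-methoxy-3,5-bis(methoxymethoxy)benzene | COCOc1cc(OC)cc(OCOC)c1 | intermediate
14 | [4-methoxy-2,6-bis(methoxymethoxy)phenyl]lithium | [Li]c1c(OCOC)cc(OC)cc1OCOC | intermediate
15 | lithium (1RS,3S)-3-{[4-(methoxymethoxy)benzoyl]oxy}-1-[4-methoxy-2,6-bis(methoxymethoxy)phenyl]-5-[4-(methoxymethoxy)phenyl]pentan-1-olate | [Li]OC(C[C@H](CCc1ccc(OCOC)cc1)OC(=O)c1ccc(OCOC)cc1)c1c(OCOC)cc(OC)cc1OCOC | intermediate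
16 | (1RS,3S)-1-[4-methoxy-2,6-bis(methoxymethoxy)phenyl]-5-[4-(methoxymethoxy)phenyl]-1-[(trimethylsilyl)oxy]pentan-3-yl 4-(methoxymethoxy)benzoate | C[Si](C)(C)OC(C[C@H](CCc1ccc(OCOC)cc1)OC(=O)c1ccc(OCOC)cc1)c1c(OCOC)cc(OC)cc1OCOC | intermediate
17 | {[(1RS,3S)-1-[4-methoxy-2,6-bis(methoxymethoxy)phenyl]-5-[4-(methoxymethoxy)phenyl]-3-({1-[4-(methoxymethoxy)phenyl]ethenyl}oxy)pentyl]oxy}trimethylsilane | C[Si](C)(C)OC(C[C@H](CCc1ccc(OCOC)cc1)OC(=C)c1ccc(OCOC)cc1)c1c(OCOC)cc(OC)cc1OCOC | intermediate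
18 | (3R)-1-[4-methoxy-2,6-bis(methoxymethoxy)phenyl]-5-[4-(methoxymethoxy)phenyl]-3-({1-[4-(methoxymethoxy)phenyl]ethenyl}oxy)pentan-1-ylium triflate (benzylic cation) | [CH+](C[C@H](CCc1ccc(OCOC)cc1)OC(=C)c1ccc(OCOC)cc1)c1c(OCOC)cc(OC)cc1OCOC.[O-]S(=O)(=O)C(F)(F)F | intermediate
19 | (4R,6S)-4-[4-methoxy-2,6-bis(methoxymethoxy)phenyl]-2-[4-(methoxymethoxy)phenyl]-6-{2-[4-(methoxymethoxy)phenyl]ethyl}-3,4,5,6-tetrahydropyran-1-ium triflate (cyclic oxocarbenium ion, O1=C2) | COc1cc(OCOC)c([C@@H]2C[C@H](CCc3ccc(OCOC)cc3)[O+]=C(c3ccc(OCOC)cc3)C2)c(OCOC)c1.[O-]S(=O)(=O)C(F)(F)F | intermediate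
20 | (2S,4R,6S)-4-[4-methoxy-2,6-bis(methoxymethoxy)phenyl]-2-[4-(methoxymethoxy)phenyl]-6-{2-[4-(methoxymethoxy)phenyl]ethyl}oxane | COc1cc(OCOC)c([C@@H]2C[C@H](CCc3ccc(OCOC)cc3)O[C@H](c3ccc(OCOC)cc3)C2)c(OCOC)c1 | intermediate
21 | (2S,4R,6S)-4-[3-bromo-4-methoxy-2,6-bis(methoxymethoxy)phenyl]-2-[4-(methoxymethoxy)phenyl]-6-{2-[4-(methoxymethoxy)phenyl]ethyl}oxane | COc1cc(OCOC)c([C@@H]2C[C@H](CCc3ccc(OCOC)cc3)O[C@H](c3ccc(OCOC)cc3)C2)c(OCOC)c1Br | intermediate
22 | diethyl {2-[methoxy(methyl)amino]-2-oxoethyl}phosphonate | CCOP(=O)(CC(=O)N(C)OC)OCC | starting material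
23 | sodium salt of the carbanion of diethyl {2-[methoxy(methyl)amino]-2-oxoethyl}phosphonate | CCOP(=O)([CH-]C(=O)N(C)OC)OCC.[Na+] | intermediate
24 | (2E)-N-methoxy-3-[4-(methoxymethoxy)phenyl]-N-methylprop-2-enamide | CON(C)C(=O)/C=C/c1ccc(OCOC)cc1 | intermediate
25 | {6-methoxy-2,4-bis(methoxymethoxy)-3-[(2S,4R,6S)-2-[4-(methoxymethoxy)phenyl]-6-{2-[4-(methoxymethoxy)phenyl]ethyl}oxan-4-yl]phenyl}lithium | COc1cc(OCOC)c([C@@H]2C[C@H](CCc3ccc(OCOC)cc3)O[C@H](c3ccc(OCOC)cc3)C2)c(OCOC)c1[Li] | intermediate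
26 | lithium (2E)-1-[methoxy(methyl)amino]-1-{6-methoxy-2,4-bis(methoxymethoxy)-3-[(2S,4R,6S)-2-[4-(methoxymethoxy)phenyl]-6-{2-[4-(methoxymethoxy)phenyl]ethyl}oxan-4-yl]phenyl}-3-[4-(methoxymethoxy)phenyl]prop-2-en-1-olate | COc1cc(OCOC)c([C@@H]2C[C@H](CCc3ccc(OCOC)cc3)O[C@H](c3ccc(OCOC)cc3)C2)c(OCOC)c1C(O[Li])(N(C)OC)/C=C/c1ccc(OCOC)cc1 | intermediate
27 | (2E)-1-{6-methoxy-2,4-bis(methoxymethoxy)-3-[(2S,4R,6S)-2-[4-(methoxymethoxy)phenyl]-6-{2-[4-(methoxymethoxy)phenyl]ethyl}oxan-4-yl]phenyl}-3-[4-(methoxymethoxy)phenyl]prop-2-en-1-one | COc1cc(OCOC)c([C@@H]2C[C@H](CCc3ccc(OCOC)cc3)O[C@H](c3ccc(OCOC)cc3)C2)c(OCOC)c1C(=O)/C=C/c1ccc(OCOC)cc1 | intermediate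
28 | (2E)-1-{2,4-dihydroxy-3-[(2S,4R,6S)-2-(4-hydroxyphenyl)-6-[2-(4-hydroxyphenyl)ethyl]oxan-4-yl]-6-methoxyphenyl}-3-(4-hydroxyphenyl)prop-2-en-1-one | COc1cc(O)c([C@@H]2C[C@H](CCc3ccc(O)cc3)O[C@H](c3ccc(O)cc3)C2)c(O)c1C(=O)/C=C/c1ccc(O)cc1 | target

**Count**

Total steps: 14. Longest linear sequence: 11 (steps 1, 2, 3, 5, 6, 8, 9, 10, 11, 13, 14).

**Steps most likely to fail**

1. Step 10 (the proposed new method). What may go wrong:
- hydride capture or proton loss of the benzylic cation before the C–C bond forms;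
- reversible capture of the cation by an ortho MOM oxygen followed by loss of that protecting group;
- protonation and reduction of the enol ether by adventitious acid;
- poor facial selectivity at C4.

Fallback with known chemistry, setting out from 6 and 7 and coming back at 20: a Prins cyclisation of 6 with 7 (Ph3SiOReO3 cat., CH2Cl2, rt) should give the all-cis (2S,4R,6S)-2-[4-(methoxymethoxy)phenyl]-6-{2-[4-(methoxymethoxy)phenyl]ethyl}oxan-4-ol F1. Dess–Martin oxidation should give (2S,6S)-2-[4-(methoxymethoxy)phenyl]-6-{2-[4-(methoxymethoxy)phenyl]ethyl}oxan-4-one F2. Addition of aryllithium 14 (with CeCl3 to suppress enolisation) should give the tertiary carbinol (2S,6S)-4-[4-methoxy-2,6-bis(methoxymethoxy)phenyl]-2-[4-(methoxymethoxy)phenyl]-6-{2-[4-(methoxymethoxy)phenyl]ethyl}oxan-4-ol F3 as either C4 epimer. PPTS-catalysed dehydration should give the two alkene isomers, the C3=C4 compound (2S,6S)-4-[4-methoxy-2,6-bis(methoxymethoxy)phenyl]-2-[4-(methoxymethoxy)phenyl]-6-{2-[4-(methoxymethoxy)phenyl]ethyl}-5,6-dihydro-2H-pyran F4 and the C4=C5 compound (2S,6S)-4-[4-methoxy-2,6-bis(methoxymethoxy)phenyl]-2-[4-(methoxymethoxy)phenyl]-6-{2-[4-(methoxymethoxy)phenyl]ethyl}-3,6-dihydro-2H-pyran F5. Hydrogen-atom-transfer hydrogenation of the mixture (Mn(dpm)3, PhSiH3, t-BuOOH, i-PrOH) should deliver hydrogen to the tertiary benzylic radical from the axial direction and so place ring A equatorial, which is 20.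

2. Step 8. What may go wrong:
- 1,3-acyl migration in the lithium alkoxide before it is silylated;
- base-induced β-elimination of the aroyloxy group from the aldehyde;
- competing attack of the aryllithium on the ester.

Fallback, setting out from 13 and 11 and coming back at 16: aryllithium 14 is quenched with I2 to give 2-iodo-5-methoxy-1,3-bis(methoxymethoxy)benzene F6. F6 is then coupled with 11 in a Nozaki–Hiyama–Kishi reaction run with manganese turnover (CrCl2 cat., NiCl2 cat., Mn powder, TMSCl, DMF/DME, rt). The arylchromium species is not basic and does not attack esters, and the chromium alkoxide is silylated as it forms, so 16 should be obtained directly.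

3. Step 13. What may go wrong:
- conjugate instead of carbonyl addition;
- slow attack by the di-ortho-substituted aryllithium, with protonation taking over;
- Michael addition of the liberated hydroxylamine to the enone on work-up.

Fallback, setting out from 21 and coming back at 27: aryllithium 25 is acylated with N-methoxy-N-methylacetamide to give 1-{6-methoxy-2,4-bis(methoxymethoxy)-3-[(2S,4R,6S)-2-[4-(methoxymethoxy)phenyl]-6-{2-[4-(methoxymethoxy)phenyl]ethyl}oxan-4-yl]phenyl}ethan-1-one F7. A Claisen–Schmidt condensation of F7 with 7 (KOH, EtOH, rt), a reaction with close precedent on 2',6'-dioxygenated acetophenones, should give 27 as the (E)-enone.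

**Further compounds**

F1 | step 10 | (2S,4R,6S)-2-[4-(methoxymethoxy)phenyl]-6-{2-[4-(methoxymethoxy)phenyl]ethyl}oxan-4-ol | O[C@@H]1C[C@H](CCc2ccc(OCOC)cc2)O[C@H](c2ccc(OCOC)cc2)C1
F2 | step 10 | (2S,6S)-2-[4-(methoxymethoxy)phenyl]-6-{2-[4-(methoxymethoxy)phenyl]ethyl}oxan-4-one | O=C1C[C@H](CCc2ccc(OCOC)cc2)O[C@H](c2ccc(OCOC)cc2)C1
F3 | step 10 | (2S,6S)-4-[4-methoxy-2,6-bis(methoxymethoxy)phenyl]-2-[4-(methoxymethoxy)phenyl]-6-{2-[4-(methoxymethoxy)phenyl]ethyl}oxan-4-ol (either C4 epimer) | COc1cc(OCOC)c(C2(O)C[C@H](CCc3ccc(OCOC)cc3)O[C@H](c3ccc(OCOC)cc3)C2)c(OCOC)c1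
F4 | step 10 | (2S,6S)-4-[4-methoxy-2,6-bis(methoxymethoxy)phenyl]-2-[4-(methoxymethoxy)phenyl]-6-{2-[4-(methoxymethoxy)phenyl]ethyl}-5,6-dihydro-2H-pyran | COc1cc(OCOC)c(C=2C[C@H](CCc3ccc(OCOC)cc3)O[C@H](c3ccc(OCOC)cc3)C=2)c(OCOC)c1
F5 | step 10 | (2S,6S)-4-[4-methoxy-2,6-bis(methoxymethoxy)phenyl]-2-[4-(methoxymethoxy)phenyl]-6-{2-[4-(methoxymethoxy)phenyl]ethyl}-3,6-dihydro-2H-pyran | COc1cc(OCOC)c(C2=C[C@H](CCc3ccc(OCOC)cc3)O[C@H](c3ccc(OCOC)cc3)C2)c(OCOC)c1
F6 | step 8 | 2-iodo-5-methoxy-1,3-bis(methoxymethoxy)benzene | Ic1c(OCOC)cc(OC)cc1OCOC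
F7 | step 13 | 1-{6-methoxy-2,4-bis(methoxymethoxy)-3-[(2S,4R,6S)-2-[4-(methoxymethoxy)phenyl]-6-{2-[4-(methoxymethoxy)phenyl]ethyl}oxan-4-yl]phenyl}ethan-1-one | COc1cc(OCOC)c([C@@H]2C[C@H](CCc3ccc(OCOC)cc3)O[C@H](c3ccc(OCOC)cc3)C2)c(OCOC)c1C(C)=O
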